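Assumption: (2S)-naringenin (citrus-derived, CAS 480-41-1) is bought as the single enantiomer and its ee is checked by chiral HPLC on receipt; geranyl acetate is the commercial (E)-isomer.

Abbreviations: dF(Me)ppy = cyclometalated 2-(2,4-difluorophenyl)-5-methylpyridine; dtbbpy = 4,4′-di-tert-butyl-2,2′-bipyridine; dme = 1,2-dimethoxyethane.

**Retrosynthetic overview**

1. Rings A, B and C and the only stereocentre (C2, S) are bought intact in (2S)-naringenin 1; no ring is formed in the route.
2. The single disconnection is the 4′-O–CH2 ether bond, which leads back to 1 and (E)-geranyl acetate 2.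
3. That bond is made directly on unprotected 1 in a visible-light step: the ring B hydroxyl is selected by homolysis of its weak O–H bond (phenoxyl radical 3) and coupled with a geranylnickel species from 2, giving the target 4.
4. The medium contains no strong base or acid, so C2 (prone to retro-oxa-Michael opening) and the (E)-olefin are preserved.

**Route**

Step 1
Reactants: 1 (2S)-naringenin; 2 geranyl acetate
Product: 4 (2S)-4′-O-geranylnaringenin, via naringenin 4′-oxyl radical 3 (not isolated)
Conditions: 2 (1.5 equiv), [Ir(dF(Me)ppy)2(dtbbpy)]PF6 (1 mol%), NiBr2(dme) (5 mol%), dtbbpy (6 mol%), 2,4,6-collidine (2 equiv), degassed MeCN (0.05 M), 450 nm LEDs, Ar, 15 °C, 16 h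
Reagents that add atoms: none
Why: Proposed new method: a thermodynamically gated nickel/photoredox allylic O-alkylation of a free phenol, in which the excited iridium photocatalyst (about +0.97 V vs SCE) with collidine (conjugate acid pKa about 15 in MeCN) can remove H• only from O–H bonds weaker than about 89 kcal/mol, which in 1 is the ring B 4′-OH (estimated about 87) and not the para-acyl 7-OH (about 92) or the chelated 5-OH (above 95), while collidine is far too weak to ionise the 7-OH, so there is no phenolate alkylation and no base-induced racemisation at C2 (bought in 1 and never touched); radical 3 is trapped by the cationic η3-geranyl complex of divalent nickel formed from zerovalent nickel and 2, the trivalent nickel aryloxide reductively eliminates at the unhindered CH2 terminus faster than syn/anti exchange to give the linear (E)-ether, the reduced photocatalyst (about −1.4 V) returns monovalent nickel to zerovalent nickel, acetate takes the proton from collidinium, and the product has no O–H below the gate so the reaction stops at the mono-ether; the closest known reaction types are nickel/photoredox C–O cross-coupling of aryl halides with alcohols, multi-site proton-coupled electron transfer activation of phenol O–H bonds and nickel-catalysed allylic substitution of allyl acetates.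

**Compound list**

1 | (2S)-naringenin, (2S)-5,7-dihydroxy-2-(4-hydroxyphenyl)-2,3-dihydro-4H-chromen-4-one | Oc1ccc([C@@H]2CC(=O)c3c(O)cc(O)cc3O2)cc1 | starting material
2 | geranyl acetate, (2E)-3,7-dimethylocta-2,6-dien-1-yl acetate | CC(C)=CCC/C(C)=C/COC(C)=O | starting material
3 | (2S)-naringenin 4′-oxyl radical (ring B phenoxyl radical, O-centred) | [O]c1ccc([C@@H]2CC(=O)c3c(O)cc(O)cc3O2)cc1 | intermediate
4 | (2S)-4′-O-geranylnaringenin, (2S)-2-{4-[(2E)-3,7-dimethylocta-2,6-dien-1-yloxy]phenyl}-5,7-dihydroxy-2,3-dihydro-4H-chromen-4-one | CC(C)=CCC/C(C)=C/COc1ccc([C@@H]2CC(=O)c3c(O)cc(O)cc3O2)cc1 | target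

**Step count and risks**

Total step count: 1. Longest linear sequence: 1 step.

Steps most likely to fail: the route has a single step, so it is the only entry.

Step 1 (the proposed new method). The ways it can fail are:
- Wrong site: geranylation at O7, or C-geranylation at C6/C8 of ring A, if neutral ring A attacks the allylnickel cation directly.
- Radical loss: dimerisation of radical 3, or its oxidation to a quinone methide with loss of the C2 hydrogen, which would erode ee.
- Olefin or regiochemistry erosion: neryl or linalyl ether from syn/anti exchange or elimination at the tertiary terminus.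
- Catalyst diversion: geranyl–geranyl homocoupling on nickel.

The product must therefore be checked by chiral HPLC, by NOE for the E-olefin, and by HMBC from the OCH2 protons to C4′.

Fallback for step 1 (known chemistry, sets out from 1 and comes back to the route at 4). The acidic 7-OH of 1 alone is silylated with i-Pr3SiCl (1.05 equiv) and i-Pr2NEt in CH2Cl2/DMF at −20 to 0 °C. The amine ionises only the 7-OH, and the 5-OH is chelated. This gives (2S)-7-O-triisopropylsilylnaringenin F1. The free 4′-OH of F1 is then coupled with commercial geraniol in a Mitsunobu reaction (PPh3, DIAD, THF, 0 °C to rt). This is a neutral SN2 displacement at C1 of the alkoxyphosphonium, so the ether is linear, the E-olefin is retained and C2 is untouched. It gives (2S)-4′-O-geranyl-7-O-triisopropylsilylnaringenin F2. The silyl group is removed with Bu4NF buffered with AcOH (1:1, THF, 0 °C), which spares the allylic ether and the stereocentre and delivers 4. The cost is three steps in place of one.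

**Further compounds**

F1 | step 1 | (2S)-7-O-triisopropylsilylnaringenin | Oc1ccc([C@@H]2CC(=O)c3c(O)cc(O[Si](C(C)C)(C(C)C)C(C)C)cc3O2)cc1
F2 | step 1 | (2S)-4′-O-geranyl-7-O-triisopropylsilylnaringenin | CC(C)=CCC/C(C)=C/COc1ccc([C@@H]2CC(=O)c3c(O)cc(O[Si](C(C)C)(C(C)C)C(C)C)cc3O2)cc1
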